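**Strategy.** The route rests on disconnecting C5–C6 of the tetradecenyl chain on N1, the bond between the alkene carbon and the first methylene of the nonyl tether to the pyridine ring. Because C5 is the sp2 terminus of a cis-alkene and C6 a primary sp3 carbon, a stereoretentive B-alkyl Suzuki–Miyaura coupling joins, in the last step, the complete cis-fused cyclopenta[c]isoxazolidine bearing a (Z)-5-iodopent-4-enyl group on N1 to the 9-BBN adduct of 3-(non-8-enyl)pyridine. The bicycle (C3, C3a, C6a) arises from an auxiliary-controlled intramolecular nitrone–alkene cycloaddition; both pyridine halves come from one alkene, 3-(non-8-enyl)pyridine.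

Key step: step 14

Assumption: the facial selectivity of step 8 (the enantiomer of the α-mannofuranosyl nitrone being chosen so that 6aR is formed) is predicted from the kinetic-anomeric-effect model for N-glycosyl nitrones, with the Z nitrone reacting in the rotamer that turns the nitrone oxygen toward C2' and the alkene adding anti to the C1'–O4' bond; it is not established for this substrate.

Remark: compound 15 is drawn as its ring tautomer (N-glycosylhydroxylamine), which is the form that condenses with the aldehyde.

**Route**

Step 1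
Reactants: 1 3-methylpyridine; 2 8-bromooct-1-ene
Product: 4 3-(non-8-en-1-yl)pyridine, via picolyllithium 3 (not isolated)
Conditions: LiN(iPr)2, THF, −78 °C; then 2, −78 °C → rt
Reagents that add atoms: none
Why: Lateral deprotonation of the 3-methyl group gives the picolyl anion, which is alkylated by the primary bromide in an SN2 reaction that leaves the terminal alkene untouched.

Step 2
Reactants: 4 3-(non-8-en-1-yl)pyridine
Product: 6 9-(pyridin-3-yl)nonan-1-ol, via alkyldicyclohexylborane 5 (not isolated)
Conditions: BH3·SMe2, cyclohexene (2 equiv per boron), THF, 0 °C (gives Cy2BH, used in excess); then 4, 0 °C → rt; then aq. NaOH, 30% H2O2, 0 °C → rt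
Reagents that add atoms: hydrogen peroxide, OO
Why: Hydroboration–oxidation: dicyclohexylborane, formed completely before 4 is added so that no free BH3 is left to bind the pyridine nitrogen, adds anti-Markovnikov to the terminal alkene, and alkaline peroxide converts the primary C–B bond into C–OH.

Step 3
Reactants: 6 9-(pyridin-3-yl)nonan-1-ol
Product: 7 9-(pyridin-3-yl)nonanal
Conditions: (COCl)2, DMSO, CH2Cl2, −78 °C; Et3N, → rt
Reagents that add atoms: none
Why: Swern oxidation takes the primary alcohol to the aldehyde without over-oxidation and tolerates the basic pyridine.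

Step 4
Reactants: 8 methyl 5-bromopentanoate; 9 triphenylphosphine
Product: 10 (5-methoxy-5-oxopentyl)triphenylphosphonium bromide
Conditions: MeCN, reflux
Reagents that add atoms: none
Why: SN2 quaternisation of triphenylphosphine by the primary bromide gives the phosphonium salt for the Wittig reaction.

Step 5
Reactants: 10 (5-methoxy-5-oxopentyl)triphenylphosphonium bromide; 7 9-(pyridin-3-yl)nonanal
Product: 12 methyl (5Z)-14-(pyridin-3-yl)tetradec-5-enoate, via phosphonium ylide 11 (not isolated)
Conditions: NaN(SiMe3)2, THF, −78 °C; then 7, −78 °C → rt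
Reagents that add atoms: none
Why: Wittig olefination with a non-stabilised ylide under lithium-free conditions should close kinetically to the cis-oxaphosphetane and so give the (5Z)-alkene.

Step 6
Reactants: 12 methyl (5Z)-14-(pyridin-3-yl)tetradec-5-enoate
Product: 13 (5Z)-14-(pyridin-3-yl)tetradec-5-enal
Conditions: iBu2AlH, CH2Cl2, −78 °C; MeOH, aq. KNaC4H4O6
Reagents that add atoms: none
Why: Partial reduction of the methyl ester: the aluminium hemiacetal formed at −78 °C should persist until the quench and then release the aldehyde, the isolated Z-alkene being inert to the hydride.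

Step 7
Reactants: 14 2,3:5,6-di-O-isopropylidene-α-mannofuranose
Product: 15 2,3:5,6-di-O-isopropylidenemannose oxime (ring tautomer drawn)
Conditions: NH2OH·HCl, NaHCO3, EtOH–H2O, 60 °C
Reagents that add atoms: hydroxylamine hydrochloride, NO.Cl
Why: Oxime formation at the masked aldehyde of the lactol gives the sugar oxime, which equilibrates with the N-glycosylhydroxylamine needed for nitrone formation, the four sugar stereocentres being untouched.

Step 8
Reactants: 13 (5Z)-14-(pyridin-3-yl)tetradec-5-enal; 15 2,3:5,6-di-O-isopropylidenemannose oxime, using the enantiomer that gives 6aR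
Product: 17 (3S,3aS,6aR)-1-(2,3:5,6-di-O-isopropylidene-α-mannofuranosyl)-3-[8-(pyridin-3-yl)octyl]hexahydro-1H-cyclopenta[c]isoxazole, via N-glycosyl nitrone 16 (not isolated)
Conditions: toluene, MgSO4, 110 °C
Reagents that add atoms: none
Why: Condensation gives the (Z)-N-glycosyl nitrone, which should undergo an intramolecular nitrone–alkene 1,3-dipolar cycloaddition in which the three-carbon tether enforces the cis ring fusion (C3a/C6a), suprafacial addition to the (5Z)-alkene places the side chain at C3 cis to the ring CH2 on C3a, and the mannofuranosyl auxiliary (alkene adding anti to the C1'–O4' bond on the exposed nitrone face) selects the face that gives 6aR, any minor diastereomer being removable by chromatography.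

Step 9
Reactants: 17 (3S,3aS,6aR)-1-(2,3:5,6-di-O-isopropylidene-α-mannofuranosyl)-3-[8-(pyridin-3-yl)octyl]hexahydro-1H-cyclopenta[c]isoxazole
Product: 18 (3S,3aS,6aR)-3-[8-(pyridin-3-yl)octyl]hexahydro-1H-cyclopenta[c]isoxazole
Conditions: NH2OH·HCl, NaOAc, MeOH–H2O, 60 °C; then aq. NaHCO3
Reagents that add atoms: none
Why: Transglycosylation: the acid-labile glycosylamine bond C1'–N1 should ionise to a furanosyl oxocarbenium ion that hydroxylamine captures, releasing the N–H isoxazolidine with its three stereocentres and its N–O bond intact and returning the auxiliary as oxime 15.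

Step 10
Reactants: 19 pent-4-yn-1-ol
Product: 20 5-iodopent-4-yn-1-ol
Conditions: N-iodosuccinimide, AgNO3 (cat.), acetone, rt
Reagents that add atoms: N-iodosuccinimide, O=C1CCC(=O)N1I
Why: Silver-catalysed electrophilic iodination of the terminal alkyne (through the silver acetylide) gives the 1-iodoalkyne and leaves the alcohol free.

Step 11
Reactants: 20 5-iodopent-4-yn-1-ol
Product: 21 (4Z)-5-iodopent-4-en-1-ol
Conditions: 2-nitrobenzenesulfonohydrazide, Et3N, THF–iPrOH, rt
Reagents that add atoms: none
Why: Diimide cis-reduction: diimide released from the sulfonyl hydrazide transfers two hydrogens to the same face of the iodoalkyne through a cyclic transition state, so the (Z)-alkenyl iodide should form without reduction of the C–I bond.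

Step 12
Reactants: 21 (4Z)-5-iodopent-4-en-1-ol
Product: 22 (4Z)-5-iodopent-4-enal
Conditions: Dess–Martin periodinane, CH2Cl2, rt
Reagents that add atoms: none
Why: Dess–Martin oxidation gives the aldehyde under mild non-basic conditions that should neither isomerise the Z-alkenyl iodide nor over-oxidise.

Step 13
Reactants: 18 (3S,3aS,6aR)-3-[8-(pyridin-3-yl)octyl]hexahydro-1H-cyclopenta[c]isoxazole; 22 (4Z)-5-iodopent-4-enal
Product: 24 (3S,3aS,6aR)-1-[(4Z)-5-iodopent-4-en-1-yl]-3-[8-(pyridin-3-yl)octyl]hexahydro-1H-cyclopenta[c]isoxazole, via iminium acetate 23 (not isolated)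
Conditions: NaBH(OAc)3, AcOH, ClCH2CH2Cl, rt
Reagents that add atoms: none
Why: Reductive amination: the weakly basic N–H isoxazolidine condenses with the aldehyde to an N-alkoxyiminium ion that the acetoxyborohydride reduces, which alkylates N1 selectively because the pyridine nitrogen cannot form an iminium ion, while the alkenyl iodide and all stereocentres are unaffected.

Step 14
Reactants: 4 3-(non-8-en-1-yl)pyridine; 24 (3S,3aS,6aR)-1-[(4Z)-5-iodopent-4-en-1-yl]-3-[8-(pyridin-3-yl)octyl]hexahydro-1H-cyclopenta[c]isoxazole
Product: 26 (3S,3aS,6aR)-1-[(4Z)-14-(pyridin-3-yl)tetradec-4-en-1-yl]-3-[8-(pyridin-3-yl)octyl]hexahydro-1H-cyclopenta[c]isoxazole, via B-alkyl-9-BBN 25 (not isolated)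
Conditions: 4, 9-BBN dimer (excess), THF, 0 → 60 °C; aq. Cs2CO3; then 24, PdCl2(dppf) (cat.), AsPh3, DMF, rt
Reagents that add atoms: none
Why: Anti-Markovnikov hydroboration of the terminal alkene of 4 gives the primary B-alkyl-9-BBN 25; zerovalent palladium inserts into the C(sp2)–I bond of 24, the base-activated borane transfers its primary alkyl group to divalent palladium, and reductive elimination forms the C5–C6 bond of the N1 chain. The closest known reaction type is the B-alkyl Suzuki–Miyaura cross-coupling of (Z)-alkenyl iodides. No ring is closed and no new stereocentre is made; the one stereochemical element at stake, the (4Z) geometry, should be carried over because oxidative addition, transmetalation and reductive elimination are all stereoretentive at the alkenyl carbon. The step needs chemoselectivity for the alkenyl iodide over the N–O bond and the two pyridine rings, and transfer of the primary chain in preference to the secondary B–C bonds of the bicyclic borane; the room-temperature conditions, the wide-bite-angle dppf ligand (fast reductive elimination, little β-hydride elimination) and the reluctance of the 9-BBN cage carbons to transmetalate should secure both. Reversible N→B coordination by the pyridine is offset by excess 9-BBN and warming, and residual B–H is destroyed by the aqueous base before the iodide is added.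

**Compound list**

1 | 3-methylpyridine | Cc1cccnc1 | starting material
2 | 8-bromooct-1-ene | C=CCCCCCCBr | starting material
3 | (pyridin-3-ylmethyl)lithium | [Li]Cc1cccnc1 | intermediate
4 | 3-(non-8-en-1-yl)pyridine | C=CCCCCCCCc1cccnc1 | intermediate
5 | dicyclohexyl[9-(pyridin-3-yl)nonyl]borane | C1CCCCC1B(CCCCCCCCCc1cccnc1)C1CCCCC1 | intermediate
6 | 9-(pyridin-3-yl)nonan-1-ol | OCCCCCCCCCc1cccnc1 | intermediate
7 | 9-(pyridin-3-yl)nonanal | O=CCCCCCCCCc1cccnc1 | intermediate
8 | methyl 5-bromopentanoate | COC(=O)CCCCBr | starting material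
9 | triphenylphosphine | c1ccc(cc1)P(c1ccccc1)c1ccccc1 | starting material
10 | (5-methoxy-5-oxopentyl)triphenylphosphonium bromide | COC(=O)CCCC[P+](c1ccccc1)(c1ccccc1)c1ccccc1.[Br-] | intermediate
11 | methyl 5-(triphenylphosphoranylidene)pentanoate (ylide) | COC(=O)CCCC=P(c1ccccc1)(c1ccccc1)c1ccccc1 | intermediate
12 | methyl (5Z)-14-(pyridin-3-yl)tetradec-5-enoate | COC(=O)CCC/C=C\CCCCCCCCc1cccnc1 | intermediate
13 | (5Z)-14-(pyridin-3-yl)tetradec-5-enal | O=CCCC/C=C\CCCCCCCCc1cccnc1 | intermediate
14 | 2,3:5,6-di-O-isopropylidene-α-mannofuranose (one enantiomer; the SMILES of 14–17 omit the stereocentres of the sugar) | OC1OC(C2COC(C)(C)O2)C2OC(C)(C)OC12 | starting material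
15 | 2,3:5,6-di-O-isopropylidenemannose oxime, drawn as its ring tautomer N-hydroxy-2,3:5,6-di-O-isopropylidene-α-mannofuranosylamine | ONC1OC(C2COC(C)(C)O2)C2OC(C)(C)OC12 | intermediate
16 | (Z)-N-(2,3:5,6-di-O-isopropylidene-α-mannofuranosyl) nitrone of aldehyde 13 | [O-]/[N+](=C\CCC/C=C\CCCCCCCCc1cccnc1)C1OC(C2COC(C)(C)O2)C2OC(C)(C)OC12 | intermediate
17 | (3S,3aS,6aR)-1-(2,3:5,6-di-O-isopropylidene-α-mannofuranosyl)-3-[8-(pyridin-3-yl)octyl]hexahydro-1H-cyclopenta[c]isoxazole | N1(O[C@@H](CCCCCCCCc2cccnc2)[C@H]2CCC[C@H]21)C1OC(C2COC(C)(C)O2)C2OC(C)(C)OC12 | intermediate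
18 | (3S,3aS,6aR)-3-[8-(pyridin-3-yl)octyl]hexahydro-1H-cyclopenta[c]isoxazole | N1O[C@@H](CCCCCCCCc2cccnc2)[C@H]2CCC[C@H]21 | intermediate
19 | pent-4-yn-1-ol | C#CCCCO | starting material
20 | 5-iodopent-4-yn-1-ol | IC#CCCCO | intermediate
21 | (4Z)-5-iodopent-4-en-1-ol | I/C=C\CCCO | intermediate
22 | (4Z)-5-iodopent-4-enal | I/C=C\CCC=O | intermediate
23 | (3S,3aS,6aR)-1-[(4Z)-5-iodopent-4-en-1-ylidene]-3-[8-(pyridin-3-yl)octyl]hexahydrocyclopenta[c]isoxazol-1-ium acetate | I/C=C\CCC=[N+]1O[C@@H](CCCCCCCCc2cccnc2)[C@H]2CCC[C@H]21.CC(=O)[O-] | intermediate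
24 | (3S,3aS,6aR)-1-[(4Z)-5-iodopent-4-en-1-yl]-3-[8-(pyridin-3-yl)octyl]hexahydro-1H-cyclopenta[c]isoxazole | I/C=C\CCCN1O[C@@H](CCCCCCCCc2cccnc2)[C@H]2CCC[C@H]21 | intermediate
25 | 9-[9-(pyridin-3-yl)nonyl]-9-borabicyclo[3.3.1]nonane | C(CCCCCCCCc1cccnc1)B1C2CCCC1CCC2 | intermediate
26 | (3S,3aS,6aR)-1-[(4Z)-14-(pyridin-3-yl)tetradec-4-en-1-yl]-3-[8-(pyridin-3-yl)octyl]hexahydro-1H-cyclopenta[c]isoxazole | C(=C/CCCN1O[C@@H](CCCCCCCCc2cccnc2)[C@H]2CCC[C@H]21)/CCCCCCCCCc1cccnc1 | target

**Step count**

Total step count: 14. Longest linear sequence: 9 steps (1, 2, 3, 5, 6, 8, 9, 13, 14).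

**Steps most likely to fail**

Step 8. The auxiliary may discriminate the two nitrone faces poorly. Fallback: from enal 13, condensation with NH2OH·HCl/NaOAc (EtOH, rt) should give (5Z)-14-(pyridin-3-yl)tetradec-5-enal oxime F1. On heating (xylene, 140 °C, sealed tube) the oxime should cyclise by an intramolecular oxime–olefin cycloaddition through its N–H nitrone tautomer F2 to the racemic cis-fused N–H isoxazolidine F3, which has the same relative configuration. Preparative chromatography on a chiral stationary phase should then separate the enantiomers, and the (3S,3aS,6aR) enantiomer rejoins the route as 18.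

Step 14. Hydroboration may stall through coordination of the pyridine nitrogen to boron, or alkyl transfer may lose out to protodeboronation and β-hydride elimination. Fallback: from alcohol 6, I2/PPh3/imidazole (CH2Cl2, 0 °C) should give 3-(9-iodononyl)pyridine F4, used at once to avoid self-quaternisation. Zinc insertion (Zn dust, LiCl, THF, 40 °C) should give [9-(pyridin-3-yl)nonyl]zinc iodide F5, which is coupled with iodide 24 under Negishi conditions (Pd(PPh3)4, THF, rt) to arrive directly at 26.

Step 6. Over-reduction to the primary alcohol is possible, because the pyridine nitrogen binds the aluminium hydride and excess reagent is needed. Fallback: from ester 12, full reduction with LiAlH4 (THF, 0 °C) should give (5Z)-14-(pyridin-3-yl)tetradec-5-en-1-ol F6, and Swern oxidation of F6 returns to the route at 13.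

**Further compounds**

F1 | step 8 | (5Z)-14-(pyridin-3-yl)tetradec-5-enal oxime (E/Z mixture at C=N) | ON=CCCC/C=C\CCCCCCCCc1cccnc1
F2 | step 8 | N–H nitrone tautomer of oxime F1 | [O-][NH+]=CCCC/C=C\CCCCCCCCc1cccnc1
F3 | step 8 | racemic (3S*,3aS*,6aR*)-3-[8-(pyridin-3-yl)octyl]hexahydro-1H-cyclopenta[c]isoxazole (both enantiomers drawn) | N1O[C@@H](CCCCCCCCc2cccnc2)[C@H]2CCC[C@H]21.N1O[C@H](CCCCCCCCc2cccnc2)[C@@H]2CCC[C@@H]21
F4 | step 14 | 3-(9-iodononyl)pyridine | ICCCCCCCCCc1cccnc1
F5 | step 14 | [9-(pyridin-3-yl)nonyl]zinc iodide | I[Zn]CCCCCCCCCc1cccnc1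
F6 | step 6 | (5Z)-14-(pyridin-3-yl)tetradec-5-en-1-ol | OCCCC/C=C\CCCCCCCCc1cccnc1
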